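## Retrosynthetic overview

1. Locants (furo[3,4-c]furan-1-one): C1(=O)–O2–C3(aryl)–C3a–C4H2–O5–C6(aryl)–C6a. Ring A is the lactone (C1, O2, C3, C3a, C6a); ring B is the tetrahydrofuran (C3a, C4, O5, C6, C6a). The target is the exo,exo-diaryl isomer.
2. Last disconnections: the three O-benzyl groups, then the C6–aryl bond (Friedel–Crafts arylation of the C6 oxocarbenium ion of the cis-fused lactone acetal from its convex face). This leads back to enol ether 9 (C6=C6a, C6–H).
3. Ring B of 9 is opened at C4–O5 to a cyclopropane (C6a, C3a, C4) with a formyl group on C6a (Cloke–Wilson ring expansion). Enabling feature: C6a carries both C1 and C6, so with C6 as CHO the three-membered ring is geminally doubly activated and the formyl oxygen is the future O5.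
4. Ring A and the cyclopropane arise together from an acyclic (S)-1-arylallyl 2-diazo-3-oxopropanoate by intramolecular carbene addition. Order of ring formation: ring A plus cyclopropane, then ring B by expansion, in one operation.
5. The only external chirality is C3, from lipase resolution of the vinyl carbinol of O-benzylvanillin; C3a, C6a and C6 follow from it by substrate control.

Key step: step 6

Remark: acetal 10 is used as the mixture of both C6 epimers, because both give the same oxocarbenium ion in step 8. Reagents named without a number are purchased.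

## Route

Step 1
Reactants: 1 4-(benzyloxy)-3-methoxybenzaldehyde
Product: 2 rac-1-[4-(benzyloxy)-3-methoxyphenyl]prop-2-en-1-ol
Conditions: CH2=CHMgBr, THF, −78 → 0 °C; aq. NH4Cl
Reagents that add atoms: vinylmagnesium bromide, C=C[Mg]Br
Why: Grignard 1,2-addition of the vinyl nucleophile to the aryl aldehyde gives the racemic secondary allylic alcohol; no stereocontrol is needed here.

Step 2
Reactants: 2 rac-1-[4-(benzyloxy)-3-methoxyphenyl]prop-2-en-1-ol
Product: 3 (S)-1-[4-(benzyloxy)-3-methoxyphenyl]prop-2-en-1-ol
Conditions: Novozym 435 (immobilised Candida antarctica lipase B), vinyl acetate, MTBE, 30 °C, stopped just past half conversion; chromatography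
Reagents that add atoms: none
Why: Lipase-catalysed kinetic resolution by transesterification: the enzyme should acylate the (R)-enantiomer of aryl vinyl carbinols preferentially (Kazlauskas rule, aryl as the large group), so the (S)-alcohol that carries C3 of the target should remain and is separated from the (R)-acetate.

Step 3
Reactants: 3 (S)-1-[4-(benzyloxy)-3-methoxyphenyl]prop-2-en-1-ol
Product: 4 (S)-1-[4-(benzyloxy)-3-methoxyphenyl]prop-2-en-1-yl 2-bromoacetate
Conditions: BrCH2COBr, NaHCO3, MeCN, 0 °C
Reagents that add atoms: bromoacetyl bromide, BrCC(Br)=O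
Why: O-acylation with an acyl bromide under bicarbonate buffering keeps the medium non-acidic, so the ionisable benzylic/allylic C–O bond and its configuration should survive.

Step 4
Reactants: 4 (S)-1-[4-(benzyloxy)-3-methoxyphenyl]prop-2-en-1-yl 2-bromoacetate
Product: 5 (S)-1-[4-(benzyloxy)-3-methoxyphenyl]prop-2-en-1-yl 2-diazoacetate
Conditions: TsNHNHTs, DBU, THF, 0 °C
Reagents that add atoms: N,N′-ditosylhydrazine, Cc1ccc(cc1)S(=O)(=O)NNS(=O)(=O)c1ccc(C)cc1
Why: N-alkylation of the ditosylhydrazine by the bromoacetate followed by DBU-induced loss of two sulfinates (the ditosylhydrazine route to diazoacetates) should give the diazo ester under mild basic conditions without touching the stereocentre.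

Step 5
Reactants: 5 (S)-1-[4-(benzyloxy)-3-methoxyphenyl]prop-2-en-1-yl 2-diazoacetate
Product: 7 (S)-1-[4-(benzyloxy)-3-methoxyphenyl]prop-2-en-1-yl 2-diazo-3-oxopropanoate, via iminium chloride 6 (not isolated)
Conditions: [Me2N=CHCl]Cl, 2,6-lutidine, CH2Cl2, 0 °C → rt; then aq. NaHCO3, rt
Reagents that add atoms: (chloromethylene)dimethyliminium chloride, C[N+](C)=CCl.[Cl-]; water, O
Why: Vilsmeier-type C-formylation of the nucleophilic diazo carbon gives the amidinium salt, whose mild hydrolysis unmasks the aldehyde; this is the established entry to 2-diazo-3-oxopropanoates, since diazo transfer to formylacetates proceeds with deformylation, and the lutidine buffer protects the acid-labile diazo and allylic ester groups.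

Step 6
Reactants: 7 (S)-1-[4-(benzyloxy)-3-methoxyphenyl]prop-2-en-1-yl 2-diazo-3-oxopropanoate
Product: 9 (3S,3aR)-3-[4-(benzyloxy)-3-methoxyphenyl]-3a,4-dihydro-1H,3H-furo[3,4-c]furan-1-one, via formyl cyclopropane lactone 8 (not isolated)
Conditions: Rh2(OAc)4 (1 mol %), ClCH2CH2Cl, 60 °C, slow addition of 7; then n-Bu4NI (20 mol %), 80 °C
Reagents that add atoms: none
Why: Rh2(OAc)4 converts the diazo ester into an acceptor/acceptor rhodium carbene that adds to the tethered vinyl group and closes ring A together with the cyclopropane C6a–C3a–C4; iodide then opens this formyl/lactone-activated cyclopropane by SN2 attack at the unsubstituted C4, and the formyl enolate oxygen displaces iodide to form the C4–O5 bond, overall a nucleophile-catalysed Cloke–Wilson rearrangement. The closest known reaction types are the intramolecular cyclopropanation of allylic α-diazo-β-oxo esters to 1-acyl-3-oxabicyclo[3.1.0]hexan-2-ones and the iodide- or amine-catalysed ring expansion of 1-acylcyclopropane-1-carboxylates to 4,5-dihydrofuran-3-carboxylates. Ring A closes by carbene [2+1] addition in which the three-atom ester tether enforces the cis fusion, and ring B closes by 5-exo-tet O-alkylation of the enolate. The new stereocentre C3a is controlled by C3: in the cyclopropanation transition state the allylic hydrogen eclipses the alkene (minimal allylic 1,3-strain), which places the aryl group anti to the new CH2, and C3a is kept in the ring expansion because no bond to it is broken. The step needs cleavage of C4–C6a rather than C3a–C6a and O- rather than C-alkylation; the first is secured by the primary, unhindered C4 as the SN2 site, the second because C-alkylation only returns the strained cyclopropane whereas the push–pull enol ether 9 is the thermodynamic sink.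

Step 7
Reactants: 9 (3S,3aR)-3-[4-(benzyloxy)-3-methoxyphenyl]-3a,4-dihydro-1H,3H-furo[3,4-c]furan-1-one
Product: 10 (3S,3aR,6aS)-3-[4-(benzyloxy)-3-methoxyphenyl]-6-methoxytetrahydro-1H,3H-furo[3,4-c]furan-1-one (both C6 epimers)
Conditions: MeOH–CH2Cl2, camphorsulfonic acid (0.1 equiv), 40 °C
Reagents that add atoms: methanol, CO
Why: Acid-catalysed Markovnikov addition of methanol to the enol ether (C-protonation at C6a, capture of the C6 oxocarbenium ion) gives the mixed cyclic acetal; protonation of C6a gives the cis-fused bicycle, the only low-strain fusion of two five-membered rings, under thermodynamic control because the enol ether re-forms reversibly.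

Step 8
Reactants: 10 (3S,3aR,6aS)-3-[4-(benzyloxy)-3-methoxyphenyl]-6-methoxytetrahydro-1H,3H-furo[3,4-c]furan-1-one; 11 1,2-bis(benzyloxy)benzene
Product: 12 (3S,3aR,6S,6aS)-3-[4-(benzyloxy)-3-methoxyphenyl]-6-[3,4-bis(benzyloxy)phenyl]tetrahydro-1H,3H-furo[3,4-c]furan-1-one
Conditions: 11 (3 equiv), Me3SiOSO2CF3 (0.2 equiv), CH2Cl2, −40 → 0 °C
Reagents that add atoms: none
Why: Friedel–Crafts C-arylation of a cyclic oxocarbenium ion (C-aryl glycoside type): the silyl triflate ionises the acetal and the symmetric electron-rich arene attacks through its position para to an ether oxygen from the convex face of the cis-fused bicycle, which places the new aryl group exo (trans to the C6a–C1 bond) and sets C6.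

Step 9
Reactants: 12 (3S,3aR,6S,6aS)-3-[4-(benzyloxy)-3-methoxyphenyl]-6-[3,4-bis(benzyloxy)phenyl]tetrahydro-1H,3H-furo[3,4-c]furan-1-one
Product: 13 (3S,3aR,6S,6aS)-6-(3,4-dihydroxyphenyl)-3-(4-hydroxy-3-methoxyphenyl)tetrahydro-1H,3H-furo[3,4-c]furan-1-one (CNP0268159.1)
Conditions: H2 (1 atm), 10% Pd/C, EtOAc–MeOH, rt
Reagents that add atoms: none
Why: Catalytic hydrogenolysis of the three aryl benzyl ethers at atmospheric pressure and room temperature, where the benzylic lactone and cyclic benzylic ether C–O bonds are cleaved much more slowly, should free the three phenols without touching a stereocentre.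

## Compound list

1 | 4-(benzyloxy)-3-methoxybenzaldehyde (O-benzylvanillin) | COc1cc(C=O)ccc1OCc1ccccc1 | starting material
2 | rac-1-[4-(benzyloxy)-3-methoxyphenyl]prop-2-en-1-ol | COc1cc(C(O)C=C)ccc1OCc1ccccc1 | intermediate
3 | (S)-1-[4-(benzyloxy)-3-methoxyphenyl]prop-2-en-1-ol | COc1cc([C@H](C=C)O)ccc1OCc1ccccc1 | intermediate
4 | (S)-1-[4-(benzyloxy)-3-methoxyphenyl]prop-2-en-1-yl 2-bromoacetate | COc1cc([C@H](C=C)OC(=O)CBr)ccc1OCc1ccccc1 | intermediate
5 | (S)-1-[4-(benzyloxy)-3-methoxyphenyl]prop-2-en-1-yl 2-diazoacetate | COc1cc([C@H](C=C)OC(=O)C=[N+]=[N-])ccc1OCc1ccccc1 | intermediate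
6 | N-(3-{[(S)-1-[4-(benzyloxy)-3-methoxyphenyl]prop-2-en-1-yl]oxy}-2-diazo-3-oxopropylidene)-N-methylmethanaminium chloride | COc1cc([C@H](C=C)OC(=O)C(=[N+]=[N-])C=[N+](C)C)ccc1OCc1ccccc1.[Cl-] | intermediate
7 | (S)-1-[4-(benzyloxy)-3-methoxyphenyl]prop-2-en-1-yl 2-diazo-3-oxopropanoate | COc1cc([C@H](C=C)OC(=O)C(=[N+]=[N-])C=O)ccc1OCc1ccccc1 | intermediate
8 | (1R,4S,5S)-4-[4-(benzyloxy)-3-methoxyphenyl]-2-oxo-3-oxabicyclo[3.1.0]hexane-1-carbaldehyde (aryl anti to the cyclopropane CH2) | O=C[C@@]12C[C@@H]1[C@@H](c1ccc(OCc3ccccc3)c(OC)c1)OC2=O | intermediate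
9 | (3S,3aR)-3-[4-(benzyloxy)-3-methoxyphenyl]-3a,4-dihydro-1H,3H-furo[3,4-c]furan-1-one (C6=C6a enol ether) | COc1cc([C@H]2OC(=O)C3=COC[C@H]23)ccc1OCc1ccccc1 | intermediate
10 | (3S,3aR,6aS)-3-[4-(benzyloxy)-3-methoxyphenyl]-6-methoxytetrahydro-1H,3H-furo[3,4-c]furan-1-one (cis-fused, both C6 epimers) | COc1cc([C@H]2OC(=O)[C@H]3[C@@H]2COC3OC)ccc1OCc1ccccc1 | intermediate
11 | 1,2-bis(benzyloxy)benzene | c1ccc(COc2ccccc2OCc2ccccc2)cc1 | starting material
12 | (3S,3aR,6S,6aS)-3-[4-(benzyloxy)-3-methoxyphenyl]-6-[3,4-bis(benzyloxy)phenyl]tetrahydro-1H,3H-furo[3,4-c]furan-1-one | COc1cc([C@H]2OC(=O)[C@H]3[C@@H]2CO[C@@H]3c2ccc(OCc3ccccc3)c(OCc3ccccc3)c2)ccc1OCc1ccccc1 | intermediate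
13 | (3S,3aR,6S,6aS)-6-(3,4-dihydroxyphenyl)-3-(4-hydroxy-3-methoxyphenyl)tetrahydro-1H,3H-furo[3,4-c]furan-1-one | COc1cc([C@H]2OC(=O)[C@H]3[C@@H]2CO[C@@H]3c2ccc(O)c(O)c2)ccc1O | target

## Step count and risks

Total step count: 9. Longest linear sequence: 9 steps (1 → 13); arene 11 enters in step 8.

**Step 6.** The formyl-substituted rhodium carbene may be diverted before it reaches the alkene (1,2-shift of the aldehyde hydrogen to a ketene, carbene dimerisation, attack on the electron-rich arene). It may also add with too little facial discrimination by the aryl-bearing carbon, and iodide may attack the benzylic lactone carbon during the ring expansion. The fallback sets out from 3 and comes back at 8, and keeps the formyl group out of the carbene step. Alcohol 3 is esterified with 3-(ethylsulfanyl)-3-oxopropanoic acid (DCC, cat. DMAP, CH2Cl2, 0 °C) to the mixed thiomalonate S-ethyl 3-{[(S)-1-[4-(benzyloxy)-3-methoxyphenyl]prop-2-en-1-yl]oxy}-3-oxopropanethioate F1. Regitz diazo transfer (4-acetamidobenzenesulfonyl azide, Et3N, MeCN) gives the diazo thiomalonate F2. Intramolecular cyclopropanation of this diazomalonate-type substrate (Rh2(OAc)4, ClCH2CH2Cl, 60 °C) gives the thioester cyclopropane lactone S-ethyl (1S,4S,5S)-4-[4-(benzyloxy)-3-methoxyphenyl]-2-oxo-3-oxabicyclo[3.1.0]hexane-1-carbothioate F3, which is isolated and freed from any syn isomer. Fukuyama reduction (Et3SiH, Pd/C, acetone, rt) then gives aldehyde 8, here isolated, which is ring-expanded to 9 with n-Bu4NI as in the second stage of step 6.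

**Step 8.** Capture of the oxocarbenium ion by the only moderately nucleophilic arene may be slow. That would allow self-alkylation through the guaiacyl ring, acid-induced ionisation at C3, or attack from the concave face. The fallback sets out from 10 and comes back at 12, and replaces the arene by an organozinc nucleophile. Acetal 10 is converted with benzenesulfinic acid and CaCl2 (CH2Cl2, rt) into the anomeric sulfone (3S,3aR,6aR)-3-[4-(benzyloxy)-3-methoxyphenyl]-6-(phenylsulfonyl)tetrahydro-1H,3H-furo[3,4-c]furan-1-one F4 (same spatial arrangement as 10, both C6 epimers). Commercial 4-bromo-1,2-bis(benzyloxy)benzene is converted with Mg (THF) into [3,4-bis(benzyloxy)phenyl]magnesium bromide F5 and transmetalated with ZnBr2 to [3,4-bis(benzyloxy)phenyl]zinc bromide F6. Reaction of F4 with F6 (ZnBr2, THF, rt) should ionise the sulfone and transfer the aryl group to the convex face, giving 12; the lactone tolerates the organozinc reagent.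

**Step 5.** HCl released from the chloroiminium salt may protonate the diazo carbon or ionise the allylic benzylic ester, and hydrolysis of the amidinium salt may be incomplete. The fallback sets out from 5 and comes back at 7 under non-acidic conditions. DBU-catalysed aldol addition of 5 to formaldehyde (paraformaldehyde, MeCN, rt) gives (S)-1-[4-(benzyloxy)-3-methoxyphenyl]prop-2-en-1-yl 2-diazo-3-hydroxypropanoate F7. Dess–Martin oxidation (Dess–Martin periodinane, NaHCO3, CH2Cl2, 0 °C) then gives 7.

## Further compounds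

F1 | step 6 | S-ethyl 3-{[(S)-1-[4-(benzyloxy)-3-methoxyphenyl]prop-2-en-1-yl]oxy}-3-oxopropanethioate | COc1cc([C@H](C=C)OC(=O)CC(=O)SCC)ccc1OCc1ccccc1
F2 | step 6 | S-ethyl 3-{[(S)-1-[4-(benzyloxy)-3-methoxyphenyl]prop-2-en-1-yl]oxy}-2-diazo-3-oxopropanethioate | COc1cc([C@H](C=C)OC(=O)C(=[N+]=[N-])C(=O)SCC)ccc1OCc1ccccc1
F3 | step 6 | S-ethyl (1S,4S,5S)-4-[4-(benzyloxy)-3-methoxyphenyl]-2-oxo-3-oxabicyclo[3.1.0]hexane-1-carbothioate | CCSC(=O)[C@@]12C[C@@H]1[C@@H](c1ccc(OCc3ccccc3)c(OC)c1)OC2=O
F4 | step 8 | (3S,3aR,6aR)-3-[4-(benzyloxy)-3-methoxyphenyl]-6-(phenylsulfonyl)tetrahydro-1H,3H-furo[3,4-c]furan-1-one (both C6 epimers) | COc1cc([C@H]2OC(=O)[C@H]3[C@@H]2COC3S(=O)(=O)c2ccccc2)ccc1OCc1ccccc1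
F5 | step 8 | [3,4-bis(benzyloxy)phenyl]magnesium bromide | Br[Mg]c1ccc(OCc2ccccc2)c(OCc2ccccc2)c1
F6 | step 8 | [3,4-bis(benzyloxy)phenyl]zinc bromide | Br[Zn]c1ccc(OCc2ccccc2)c(OCc2ccccc2)c1
F7 | step 5 | (S)-1-[4-(benzyloxy)-3-methoxyphenyl]prop-2-en-1-yl 2-diazo-3-hydroxypropanoate | COc1cc([C@H](C=C)OC(=O)C(=[N+]=[N-])CO)ccc1OCc1ccccc1
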